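## Retrosynthetic overview
1. Target ⇒ (2S)-flavanone. The C3–OH goes in last, on the closed ring and anti to the 2-aryl group (chemical counterpart of flavanone 3β-hydroxylase).
2. (2S)-Flavanone ⇒ 2',6'-dihydroxychalcone by O1–C2 disconnection. This is a catalytic enantioselective 6-endo oxa-Michael closure on the fully unprotected chalcone (counterpart of chalcone isomerase). It sets C2, and C2 then controls C3.
3. Chalcone ⇒ 4-O-prenylphloracetophenone + vanillin (Claisen–Schmidt). The ketone ⇒ phloracetophenone + prenyl bromide.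
4. Ring order: rings A and B are bought. Ring C is the only ring made (step 3). There are no separate protecting-group steps.

Assumption: the epi-quinidine-derived thiourea gives the (2S) series. This is checked on 6 by CD (2S-flavanones show a negative band near 290 nm). If the sense is reversed, the pseudo-enantiomeric epi-quinine thiourea is used and nothing else changes.

## Route

Step 1
Reactants: 1 2,4,6-trihydroxyacetophenone; 2 prenyl bromide
Product: 3 1-[2,6-dihydroxy-4-(3-methylbut-2-enyloxy)phenyl]ethanone
Conditions: K2CO3 (1.1 equiv), 2 (1.05 equiv), acetone, reflux, 4 h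
Reagents that add atoms: prenyl bromide 2, CC(C)=CCBr
Why: Williamson etherification, in which the 4-OH is the most acidic phenol and the only one not hydrogen-bonded to the acetyl C=O, so one equivalent of weak base in an aprotic solvent gives SN2 O-alkylation there; no stereocenter is formed.

Step 2
Reactants: 3 1-[2,6-dihydroxy-4-(3-methylbut-2-enyloxy)phenyl]ethanone; 4 vanillin
Product: 5 (E)-1-[2,6-dihydroxy-4-(3-methylbut-2-enyloxy)phenyl]-3-(4-hydroxy-3-methoxyphenyl)prop-2-en-1-one
Conditions: KOH (60% aq, 20 equiv), EtOH, 0 °C→rt, 72 h, Ar; pour onto ice/2 M HCl (pH 3); fast SiO2 to remove any ring-closed racemate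
Reagents that add atoms: none
Why: Claisen–Schmidt aldol condensation run on the polyanions, where excess hydroxide keeps the product as the open chalcone polyanion, E1cB loss of water gives the conjugated (E)-enone, and cold rapid acidification releases the chalcone before it can close.

Step 3
Reactants: 5 (E)-chalcone
Product: 6 (2S)-5-hydroxy-2-(4-hydroxy-3-methoxyphenyl)-7-(3-methylbut-2-enyloxy)chroman-4-one
Conditions: N-[3,5-bis(trifluoromethyl)phenyl]-N'-[(9R)-6'-methoxycinchonan-9-yl]thiourea (10 mol %), PhMe/CH2Cl2 4:1, −20 °C, 72 h; SiO2 plug; recrystallise (EtOAc/heptane) to ≥99% ee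
Reagents that add atoms: none
Why: Proposed new method: the quinuclidine nitrogen ion-pairs with one acidic ortho-OH while the thiourea and the second, chelated ortho-OH polarise the enone carbonyl, so the phenoxide adds 6-endo to one face of the (E)-enone inside a chiral pocket as in chalcone isomerase and sets C2 as S, helped by the two ortho-OH groups being equivalent (either gives the same product), by negligible uncatalysed closure in this apolar medium, and by the 2',6'-dihydroxy pattern making closure practically irreversible at −20 °C; the closest known reaction type is the bifunctional cinchona-thiourea-catalysed asymmetric intramolecular oxa-Michael addition of 2'-hydroxychalcones and their α-ester-activated analogues to flavanones.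

Step 4
Reactants: 6 (2S)-flavanone
Product: 9 (2R,3R)-3,5-dihydroxy-2-(4-hydroxy-3-methoxyphenyl)-7-(3-methylbut-2-enyloxy)chroman-4-one, via tris-TMS enol ether 7 (not isolated), via siloxy-epoxide 8 (not isolated)
Conditions: TMSOTf (4.5 equiv), Et3N (6 equiv), CH2Cl2, −78→0 °C, dark; cold aq NaHCO3 wash, crude; DMDO (1.05 equiv, acetone), CH2Cl2, −78→−40 °C; 0.5 M HCl, THF, 0 °C, 20 min
Reagents that add atoms: DMDO, CC1(C)OO1 (the oxygen at C3); TMSOTf, C[Si](C)(C)OS(=O)(=O)C(F)(F)F (TMS groups of 7 and 8 only, lost again before 9)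
Why: Soft enolisation followed by Rubottom-type oxidation, in which no free enolate is formed (so no E1cB ring opening and no loss of C2), DMDO attacks the very electron-rich silyl enol ether much faster than the prenyl alkene and from the face anti to the 2-aryl group, and acid collapse of the siloxy-epoxide with loss of all TMS groups gives the 2,3-trans alcohol, which is 2R,3R because C2 is unchanged in space (only its CIP descriptor changes from S to R) and which is also the thermodynamic C3 epimer.

## Compound list
1 | 2,4,6-trihydroxyacetophenone | CC(=O)c1c(O)cc(O)cc1O | starting material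
2 | prenyl bromide (1-bromo-3-methylbut-2-ene) | CC(C)=CCBr | starting material
3 | 1-[2,6-dihydroxy-4-(3-methylbut-2-enyloxy)phenyl]ethanone | CC(=O)c1c(O)cc(OCC=C(C)C)cc1O | intermediate
4 | vanillin | COc1cc(C=O)ccc1O | starting material
5 | (E)-1-[2,6-dihydroxy-4-(3-methylbut-2-enyloxy)phenyl]-3-(4-hydroxy-3-methoxyphenyl)prop-2-en-1-one | COc1cc(/C=C/C(=O)c2c(O)cc(OCC=C(C)C)cc2O)ccc1O | intermediate
6 | (2S)-5-hydroxy-2-(4-hydroxy-3-methoxyphenyl)-7-(3-methylbut-2-enyloxy)chroman-4-one | COc1cc([C@H]2Oc3cc(OCC=C(C)C)cc(O)c3C(=O)C2)ccc1O | intermediate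
7 | (2S)-2-[3-methoxy-4-(trimethylsilyloxy)phenyl]-7-(3-methylbut-2-enyloxy)-4,5-bis(trimethylsilyloxy)-2H-chromene | COc1cc([C@H]2Oc3cc(OCC=C(C)C)cc(O[Si](C)(C)C)c3C(O[Si](C)(C)C)=C2)ccc1O[Si](C)(C)C | intermediate
8 | 3,4-epoxide of 7, oxirane oxygen on the face opposite the 2-aryl group (flavan numbering 2R,3R,4R) | COc1cc([C@H]2Oc3cc(OCC=C(C)C)cc(O[Si](C)(C)C)c3[C@]4(O[Si](C)(C)C)O[C@H]24)ccc1O[Si](C)(C)C | intermediate
9 | (2R,3R)-3,5-dihydroxy-2-(4-hydroxy-3-methoxyphenyl)-7-(3-methylbut-2-enyloxy)chroman-4-one (CNP0526884.1) | COc1cc([C@H]2Oc3cc(OCC=C(C)C)cc(O)c3C(=O)[C@@H]2O)ccc1O | target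

## Step count and risks
Total step count: 4. Longest linear sequence: 4 (1 → 3 → 5 → 6 → 9).

**Most likely to fail, first: step 3 (level of enantioselectivity on the unprotected chalcone).**
- The fallback sets out from 5 and comes back at 6.
- The ring is closed without control (NaOAc, EtOH, reflux) to the racemic flavanone F1.
- F1 is then resolved kinetically by asymmetric transfer hydrogenation: RuCl[(R,R)-TsDPEN](p-cymene) 1 mol %, HCO2H/Et3N 5:2, EtOAc, rt, stopped near 52% conversion.
- The (2R)-enantiomer is reduced, with hydride delivered anti to the aryl group, to the cis-(2R,4R)-flavan-4-ol F2, which is removed by chromatography.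
- Unreacted (2S)-flavanone 6 is recovered in high ee. The prenyl alkene is inert to these conditions.

**Second: step 4 (DMDO selectivity between enol ether and prenyl alkene, and integrity of C2 during silylation).**
- The fallback sets out from 5 and comes back at 9, bypassing 6–8. It uses only nucleophilic oxygen, which cannot touch the prenyl group.
- 5 is silylated (TBSOTf, 2,6-lutidine, CH2Cl2, 0 °C) to the tris-TBS chalcone F3.
- Catalytic asymmetric Weitz–Scheffer epoxidation (La(OiPr)3/(S)-BINOL/Ph3As=O 10 mol %, TBHP, MS 4 Å, THF, rt) gives the (αR,βS)-epoxychalcone F4.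
- TBAF/AcOH (1:1, THF, 0 °C) liberates the free epoxy-chalcone F5.
- F5 closes in the flask by attack of an ortho-OH at the electron-rich benzylic carbon. Cα becomes C3 (R) with its C–O bond intact, and C2 ends trans, giving 9.

**Third: step 2 (slow condensation of two phenoxide-deactivated partners).**
- The fallback sets out from 3 and 4 and comes back at 5.
- Vanillin is silylated (TBSCl, imidazole, DMF) to O-TBS-vanillin F6, which is a normal electrophilic aldehyde.
- 3 is converted into its trilithio species (LiHMDS 3.3 equiv, THF, −78 °C) and treated with F6 (−78 °C→rt).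
- This directed aldol/E1cB sequence gives the 4-O-TBS chalcone F7.
- KHF2 in MeOH at rt (weakly acidic, so the chalcone stays open) removes the silyl group to give 5.

## Further compounds
F1 | step 3 | racemic 5-hydroxy-2-(4-hydroxy-3-methoxyphenyl)-7-(3-methylbut-2-enyloxy)chroman-4-one | COc1cc(C2Oc3cc(OCC=C(C)C)cc(O)c3C(=O)C2)ccc1O
F2 | step 3 | (2R,4R)-2-(4-hydroxy-3-methoxyphenyl)-7-(3-methylbut-2-enyloxy)chromane-4,5-diol (2,4-cis) | COc1cc([C@@H]2Oc3cc(OCC=C(C)C)cc(O)c3[C@H](O)C2)ccc1O
F3 | step 4 | (E)-1-[2,6-bis(tert-butyldimethylsilyloxy)-4-(3-methylbut-2-enyloxy)phenyl]-3-[4-(tert-butyldimethylsilyloxy)-3-methoxyphenyl]prop-2-en-1-one | COc1cc(/C=C/C(=O)c2c(O[Si](C)(C)C(C)(C)C)cc(OCC=C(C)C)cc2O[Si](C)(C)C(C)(C)C)ccc1O[Si](C)(C)C(C)(C)C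
F4 | step 4 | (αR,βS)-trans-epoxide of F3 | COc1cc([C@@H]2O[C@H]2C(=O)c2c(O[Si](C)(C)C(C)(C)C)cc(OCC=C(C)C)cc2O[Si](C)(C)C(C)(C)C)ccc1O[Si](C)(C)C(C)(C)C
F5 | step 4 | (αR,βS)-trans-epoxide of chalcone 5 (all phenols free, not isolated) | COc1cc([C@@H]2O[C@H]2C(=O)c2c(O)cc(OCC=C(C)C)cc2O)ccc1O
F6 | step 2 | 4-(tert-butyldimethylsilyloxy)-3-methoxybenzaldehyde | COc1cc(C=O)ccc1O[Si](C)(C)C(C)(C)C
F7 | step 2 | (E)-3-[4-(tert-butyldimethylsilyloxy)-3-methoxyphenyl]-1-[2,6-dihydroxy-4-(3-methylbut-2-enyloxy)phenyl]prop-2-en-1-one | COc1cc(/C=C/C(=O)c2c(O)cc(OCC=C(C)C)cc2O)ccc1O[Si](C)(C)C(C)(C)C
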